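The route rests on cutting the C4''–C3' bond that ties the 2,2-dimethylpyran to ring B, together with the C8–quaternary carbon bond on ring A. Both bonds trace back to aryl ethers. One thermolysis of a flavonol bearing a 1,1-dimethylpropargyl ether on O4' and a prenyl ether on O7 therefore finishes the carbon skeleton. The step exploits that O4' of ring B has a single free ortho carbon, C3' (C5' carries OH), and that O7 of ring A adjoins C8 of the pyrone-fused ring. Propargyl Claisen shift, hydrogen shift and oxa-6π closure build the pyran. An allyl-inverting Claisen shift installs the 1,1-dimethylallyl group. The precursor comes from an acetophenone and a 2-prenylbenzaldehyde.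

Key step: step 6

Assumption: 2',4'-dihydroxy-6'-methoxyacetophenone and 2-bromo-4,5-dihydroxybenzaldehyde are taken as catalogue compounds. Flavonoid numbering is used, with C2' the prenyl-bearing carbon of ring B and C2'' (CMe2), C3'', C4'' the pyran carbons.

Step 1
Reactants: 1 2',4'-dihydroxy-6'-methoxyacetophenone
Product: 2 1-[2-hydroxy-6-methoxy-4-(3-methylbut-2-enyloxy)phenyl]ethanone
Conditions: prenyl bromide (1.05 equiv), K2CO3 (1.2 equiv), acetone, reflux
Reagents that add atoms: prenyl bromide (1-bromo-3-methylbut-2-ene), CC(C)=CCBr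
Why: Williamson etherification in which the 2-OH is locked in a hydrogen bond to the acetyl carbonyl, so the weak base ionises only the free and more acidic 4-OH, which attacks the primary carbon of prenyl bromide by SN2.

Step 2
Reactants: 3 2-bromo-4,5-dihydroxybenzaldehyde
Product: 4 4,5-dihydroxy-2-(3-methylbut-2-enyl)benzaldehyde
Conditions: tributyl(3-methylbut-2-enyl)stannane (1.2 equiv), Pd(PPh3)4 (5 mol %), DMF, 90 °C, Ar
Reagents that add atoms: tributyl(3-methylbut-2-enyl)stannane, CCCC[Sn](CCCC)(CCCC)CC=C(C)C
Why: Stille coupling in which the ortho-formyl group speeds oxidative addition of zerovalent palladium into the C–Br bond, the neutral medium tolerates the free catechol and the aldehyde, and reductive elimination from the aryl(η3-prenyl)palladium species occurs at the unsubstituted allyl terminus to give the linear prenyl arene.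

Step 3
Reactants: 4 4,5-dihydroxy-2-(3-methylbut-2-enyl)benzaldehyde
Product: 5 5-hydroxy-4-(2-methylbut-3-yn-2-yloxy)-2-(3-methylbut-2-enyl)benzaldehyde
Conditions: 3-chloro-3-methylbut-1-yne (1.1 equiv), DBU (1.1 equiv), CuCl2·2H2O (1 mol %), MeCN, 0 °C to rt
Reagents that add atoms: 3-chloro-3-methylbut-1-yne, C#CC(C)(C)Cl
Why: Copper-catalysed O-propargylation of a phenol with a tertiary propargylic chloride (a copper acetylide ionises to an allenylidene-type electrophile), in which one equivalent of base deprotonates only the 4-OH, clearly the more acidic because it is para to the formyl group, so the ether forms on O4 alone.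

Step 4
Reactants: 2 1-[2-hydroxy-6-methoxy-4-(3-methylbut-2-enyloxy)phenyl]ethanone; 5 5-hydroxy-4-(2-methylbut-3-yn-2-yloxy)-2-(3-methylbut-2-enyl)benzaldehyde
Product: 6 (E)-1-[2-hydroxy-6-methoxy-4-(3-methylbut-2-enyloxy)phenyl]-3-[5-hydroxy-4-(2-methylbut-3-yn-2-yloxy)-2-(3-methylbut-2-enyl)phenyl]prop-2-en-1-one
Conditions: KOH (50% aq.), EtOH, rt; then dilute HCl to pH 5
Reagents that add atoms: none
Why: Claisen–Schmidt condensation in which the methyl ketone enolate adds to the non-enolisable aldehyde and E1cB loss of water gives the favoured E-enone, the phenoxide of 5 being meta to the formyl group and thus not deactivating it, and the propargylic ether having no propargylic hydrogen through which base could isomerise it.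

Step 5
Reactants: 6 the (E)-chalcone
Product: 8 3-hydroxy-2-[5-hydroxy-4-(2-methylbut-3-yn-2-yloxy)-2-(3-methylbut-2-enyl)phenyl]-5-methoxy-7-(3-methylbut-2-enyloxy)chromen-4-one, via racemic trans-dihydroflavonol 7 (not isolated)
Conditions: 30% aq. H2O2, 2 M NaOH, MeOH, 0 °C to rt; then dilute HCl
Reagents that add atoms: hydrogen peroxide, OO
Why: Algar–Flynn–Oyamada reaction in which hydroperoxide anion oxidises only the electron-poor enone, the 2'-phenoxide closes ring C at the β-carbon to give trans-dihydroflavonol 7, and further peroxide dehydrogenates 7 to the flavonol and erases both transient stereocentres, while the isolated alkenes, the alkyne and the aryl ethers are inert to nucleophilic peroxide.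

Step 6
Reactants: 8 the flavonol 4'-(1,1-dimethylpropargyl) 7-prenyl bis-ether
Product: 12 5-O-methylbroussoflavonol D, via allenyl catechol 9 (not isolated), via ortho-quinone methide 10 (not isolated), via pyranoflavonol 7-O-prenyl ether 11 (not isolated)
Conditions: PhNEt2 (degassed), Ar, dark, sealed tube, 140 °C then 200 °C
Reagents that add atoms: none
Why: Two thermal [3,3] shifts of known type (the aryl propargyl ether to 2H-chromene cascade and the aromatic Claisen rearrangement of a prenyl ether, both established on flavonoid, coumarin and xanthone ethers) are run in one flask. At about 140 °C the gem-dimethyl-accelerated propargyl Claisen shift joins the alkyne terminus (later C4'') to C3' of ring B, the dienone tautomerises to allenyl catechol 9, a 1,5-hydrogen shift from O4'-H to the central allene carbon gives the Z-configured ortho-quinone methide 10, and a disrotatory oxa-6π electrocyclisation re-forms the O4'–C2'' bond, so that relative to 8 the pyran ring of 11 is closed in a net 6-endo cycloisomerisation whose only new ring bond is C3'–C4''. At about 200 °C the 7-O-prenyl ether of 11 rearranges through a six-membered transition state with allyl inversion, which sets the quaternary carbon on C8 and, after tautomerisation, frees the 7-OH of 12. Ring B selectivity is secured by the substitution pattern: of the two carbons ortho to O4', C5' bears OH, so a shift to it gives a dienone that cannot rearomatise and only reverts, whereas C3'-H can. Ring A selectivity (C8 over C6) rests on the higher C7–C8 bond order imposed by the fused pyrone, as in 7-allyloxychromones and 2-naphthyl ethers, and on the 5-OMe group, which removes the 5-OH to C4 carbonyl chelate that would favour C6 and is turned by the peri carbonyl towards C6, which it shields. No stereocentre is formed, and the basic solvent speeds both tautomerisations and keeps acid away from the new ortho-(1,1-dimethylallyl)phenol.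

Step 7
Reactants: 12 5-O-methylbroussoflavonol D
Product: 13 broussoflavonol D
Conditions: MgI2 (4 equiv), THF, 60 °C, Ar; then water
Reagents that add atoms: none
Why: Chelation-assisted demethylation in which magnesium bridges the C4 carbonyl and the peri O5 so that only this ether is activated for SN2 attack of iodide on its methyl carbon, with a Lewis acid mild enough to be known to spare a prenyl group next to a free phenol in 5-methoxyflavanones.

Compound list
1 | 1-(2,4-dihydroxy-6-methoxyphenyl)ethanone (2',4'-dihydroxy-6'-methoxyacetophenone) | CC(=O)c1c(O)cc(O)cc1OC | starting material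
2 | 1-[2-hydroxy-6-methoxy-4-(3-methylbut-2-enyloxy)phenyl]ethanone | CC(=O)c1c(O)cc(OCC=C(C)C)cc1OC | intermediate
3 | 2-bromo-4,5-dihydroxybenzaldehyde | O=Cc1cc(O)c(O)cc1Br | starting material
4 | 4,5-dihydroxy-2-(3-methylbut-2-enyl)benzaldehyde | O=Cc1cc(O)c(O)cc1CC=C(C)C | intermediate
5 | 5-hydroxy-4-(2-methylbut-3-yn-2-yloxy)-2-(3-methylbut-2-enyl)benzaldehyde | O=Cc1cc(O)c(OC(C)(C)C#C)cc1CC=C(C)C | intermediate
6 | (E)-chalcone from 2 and 5 | O=C(/C=C/c1cc(O)c(OC(C)(C)C#C)cc1CC=C(C)C)c1c(O)cc(OCC=C(C)C)cc1OC | intermediate
7 | racemic trans-3-hydroxyflavanone (dihydroflavonol) corresponding to 8, one enantiomer drawn, not isolated | CC(C)=CCc1cc(OC(C)(C)C#C)c(O)cc1[C@@H]1[C@H](C(=O)c2c(OC)cc(OCC=C(C)C)cc2O1)O | intermediate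
8 | 3-hydroxy-2-[5-hydroxy-4-(2-methylbut-3-yn-2-yloxy)-2-(3-methylbut-2-enyl)phenyl]-5-methoxy-7-(3-methylbut-2-enyloxy)chromen-4-one | O=c1c(O)c(-c2cc(O)c(OC(C)(C)C#C)cc2CC=C(C)C)oc2cc(OCC=C(C)C)cc(OC)c12 | intermediate
9 | 3'-(3-methylbuta-1,2-dienyl)-4',5'-dihydroxy-2'-prenyl flavonol (allenyl catechol), not isolated | O=c1c(O)c(-c2cc(O)c(O)c(C=C=C(C)C)c2CC=C(C)C)oc2cc(OCC=C(C)C)cc(OC)c12 | intermediate
10 | ring B ortho-quinone methide, C4' carbonyl and Z-configured C3' 3-methylbut-2-enylidene group, not isolated | O=c1c(O)c(C2=C(CC=C(C)C)/C(=C/C=C(C)C)C(=O)C(O)=C2)oc2cc(OCC=C(C)C)cc(OC)c12 | intermediate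
11 | pyranoflavonol with closed 2,2-dimethylpyran and intact 7-O-prenyl ether, not isolated | O=c1c(O)c(-c2cc(O)c3c(c2CC=C(C)C)C=CC(C)(C)O3)oc2cc(OCC=C(C)C)cc(OC)c12 | intermediate
12 | 5-O-methylbroussoflavonol D | C=CC(C)(C)c1c(O)cc(OC)c2c(=O)c(O)c(-c3cc(O)c4c(c3CC=C(C)C)C=CC(C)(C)O4)oc12 | intermediate
13 | broussoflavonol D | C=CC(C)(C)c1c(O)cc(O)c2c(=O)c(O)c(-c3cc(O)c4c(c3CC=C(C)C)C=CC(C)(C)O4)oc12 | target

Total step count: 7. Longest linear sequence: 6 steps (3, 4, 5, 6, 8, 12, 13).

Steps most likely to fail

Step 6. The pyran closure itself should be safe. The prenyl unit on O7, however, may migrate to C6 as well as to C8, may be lost as isoprene before it migrates, or the new ortho-(1,1-dimethylallyl)phenol may cyclise on prolonged heating. The fallback separates the two rearrangements and moves the ring A shift to the acetophenone stage. There the chelated 2-OH fixes the bond order in favour of C3, the later C8. It sets out from 2. Heating in PhNEt2 at 190 °C should give 1-[2,4-dihydroxy-6-methoxy-3-(2-methylbut-3-en-2-yl)phenyl]ethanone F1. MOMCl and i-Pr2NEt cap the free 4-OH to give the 4-O-MOM acetophenone F2. Claisen–Schmidt condensation with 5 gives the 3'-(1,1-dimethylallyl)chalcone F3. Algar–Flynn–Oyamada oxidation gives the 8-(1,1-dimethylallyl)flavonol propargyl ether F4. Refluxing xylene (140 °C) then only has to drive the propargyl Claisen/oxa-6π cascade, giving 7-O-MOM-5-O-methylbroussoflavonol D F5. Dilute HCl in MeOH removes the 7-O-MOM group and the route is rejoined at 12.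

Step 5. The phenoxide may close onto the α-carbon (five-membered ring, aurone pathway), which a 6'-alkoxy group is known to favour. Peroxide may also degrade the ring A aryl ketone. The fallback separates epoxidation from ring closure, so that the ring is closed under acid, where the benzylic β-carbon is attacked. It sets out from 6. MOMCl and Cs2CO3 in DMF cap both phenols to give the bis-MOM chalcone F6. Weitz–Scheffer epoxidation (H2O2, NaOH, MeOH) gives the racemic trans-epoxyketone F7, which has no free phenol and cannot cyclise. HCl in MeOH at 40 °C removes both MOM groups, and the freed 2'-OH opens the epoxide at the benzylic carbon in the 6-endo mode. This gives 7, here isolated. Brief treatment of 7 with alkaline H2O2 dehydrogenates it, and the route is rejoined at 8.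

Step 7. Magnesium may be sequestered by the 3-hydroxy-4-keto chelate so that the methyl ether is not activated. Forcing the reaction may bring Lewis acid-induced cyclisation of the 7-OH onto the neighbouring vinyl group. The fallback replaces the methyl ether from the start by an acetal that falls off under mild Brønsted acid. It sets out from 5. Commercial 2,4,6-trihydroxyacetophenone is O-prenylated at its 4-OH under Mitsunobu conditions (3-methylbut-2-en-1-ol, PPh3, DIAD, THF) to give 2,6-dihydroxy-4-prenyloxyacetophenone F8. One equivalent of MOMCl with i-Pr2NEt gives the mono-MOM acetophenone F9. Claisen–Schmidt condensation with 5 gives the 6'-O-MOM chalcone F10. Algar–Flynn–Oyamada oxidation gives the 5-O-MOM flavonol bis-ether F11. The same one-flask thermolysis as in step 6 gives 5-O-MOM-broussoflavonol D F12. Dilute HCl in MeOH at 40 °C cleaves the carbonyl-activated 5-O-MOM group, and the route is rejoined at 13.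

Further compounds
F1 | step 6 | 1-[2,4-dihydroxy-6-methoxy-3-(2-methylbut-3-en-2-yl)phenyl]ethanone | CC(=O)c1c(O)c(C(C)(C)C=C)c(O)cc1OC
F2 | step 6 | 1-[2-hydroxy-6-methoxy-4-(methoxymethoxy)-3-(2-methylbut-3-en-2-yl)phenyl]ethanone (4-O-MOM acetophenone) | CC(=O)c1c(O)c(C(C)(C)C=C)c(OCOC)cc1OC
F3 | step 6 | (E)-3'-(1,1-dimethylallyl)chalcone from F2 and 5 | O=C(/C=C/c1cc(O)c(OC(C)(C)C#C)cc1CC=C(C)C)c1c(O)c(C(C)(C)C=C)c(OCOC)cc1OC
F4 | step 6 | 8-(1,1-dimethylallyl)-7-O-MOM-5-O-methylflavonol 4'-(1,1-dimethylpropargyl) ether | C=CC(C)(C)c1c(OCOC)cc(OC)c2c(=O)c(O)c(-c3cc(O)c(OC(C)(C)C#C)cc3CC=C(C)C)oc12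
F5 | step 6 | 7-O-MOM-5-O-methylbroussoflavonol D | C=CC(C)(C)c1c(OCOC)cc(OC)c2c(=O)c(O)c(-c3cc(O)c4c(c3CC=C(C)C)C=CC(C)(C)O4)oc12
F6 | step 5 | (E)-bis-MOM chalcone | O=C(/C=C/c1cc(OCOC)c(OC(C)(C)C#C)cc1CC=C(C)C)c1c(OCOC)cc(OCC=C(C)C)cc1OC
F7 | step 5 | racemic trans-epoxyketone, one enantiomer drawn | O=C([C@H]1O[C@@H]1c1cc(OCOC)c(OC(C)(C)C#C)cc1CC=C(C)C)c1c(OCOC)cc(OCC=C(C)C)cc1OC
F8 | step 7 | 1-[2,6-dihydroxy-4-(3-methylbut-2-enyloxy)phenyl]ethanone (2,6-dihydroxy-4-prenyloxyacetophenone) | CC(=O)c1c(O)cc(OCC=C(C)C)cc1O
F9 | step 7 | 1-[2-hydroxy-6-(methoxymethoxy)-4-(3-methylbut-2-enyloxy)phenyl]ethanone (mono-MOM acetophenone) | CC(=O)c1c(O)cc(OCC=C(C)C)cc1OCOC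
F10 | step 7 | (E)-6'-O-MOM chalcone from F9 and 5 | O=C(/C=C/c1cc(O)c(OC(C)(C)C#C)cc1CC=C(C)C)c1c(O)cc(OCC=C(C)C)cc1OCOC
F11 | step 7 | 5-O-MOM flavonol 4'-(1,1-dimethylpropargyl) 7-prenyl bis-ether | O=c1c(O)c(-c2cc(O)c(OC(C)(C)C#C)cc2CC=C(C)C)oc2cc(OCC=C(C)C)cc(OCOC)c12
F12 | step 7 | 5-O-MOM-broussoflavonol D | C=CC(C)(C)c1c(O)cc(OCOC)c2c(=O)c(O)c(-c3cc(O)c4c(c3CC=C(C)C)C=CC(C)(C)O4)oc12
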